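**Retrosynthetic overview**
1. Last bond: the ester C–O between α-linolenic acid 30 and the C20 alcohol 29 (Steglich esterification).
2. Both (E)-trisubstituted olefins of 29 come from β-keto esters via (Z)-enol phosphate and Me2CuLi, then DIBAL-H; the second β-keto ester 25 comes from the acetoacetate dianion and allylic bromide 22.
3. Key C–C bond (C6–C7): crossed Claisen condensation of the acyl imidazolide of (S)-acid 13 with the lithium enolate of methyl acetate, giving β-keto ester 17.
4. Stereocentre: CBS reduction of enone 4 to (R)-allylic alcohol 5, then Johnson–Claisen chirality transfer to the (S) ring carbon (ester 9) and a one-carbon homologation (Grignard/CO2) to 13.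
5. Ring order: the only ring (the cyclohexene) is made first, by Michael/aldol annulation of isobutyraldehyde with ethyl vinyl ketone.

Assumption: the ring stereocentre written [C@@H] is (S) (ring C2 > ring C6 > side chain > H), with 2E,6E and 9Z,12Z,15Z geometries as drawn; α-linolenic acid is bought as the pure all-Z acid.

**Step 1**
Reactants: 1 isobutyraldehyde; 2 ethyl vinyl ketone (pent-1-en-3-one)
Product: 4 2,4,4-trimethylcyclohex-2-en-1-one, via 2,2-dimethyl-5-oxoheptanal 3 (not isolated)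
Conditions: cat. conc. H2SO4, neat, 45–50 °C; then toluene, reflux, Dean–Stark
Reagents that add atoms: none
Why: Acid-catalysed Michael addition of the enol of 1 to enone 2 gives keto-aldehyde 3, which closes by intramolecular aldol condensation (Robinson-type annulation) to the only possible six-membered enone, water being the sole by-product.

**Step 2**
Reactants: 4 2,4,4-trimethylcyclohex-2-en-1-one
Product: 5 (1R)-2,4,4-trimethylcyclohex-2-en-1-ol
Conditions: (S)-Me-CBS (10 mol%), BH3·SMe2 (0.7 eq), THF, −20 °C; MeOH quench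
Reagents that add atoms: none
Why: Corey–Bakshi–Shibata reduction in which the α-methylated alkenyl arm acts as the large group (as phenyl does in acetophenone), so the (S)-catalyst is expected to give the (R)-carbinol in high ee.

**Step 3**
Reactants: 5 (1R)-2,4,4-trimethylcyclohex-2-en-1-ol; 6 triethyl orthoacetate
Product: 9 ethyl [(1S)-2,6,6-trimethylcyclohex-2-en-1-yl]acetate, via mixed orthoester 7 (not isolated), via ketene acetal 8 (not isolated)
Conditions: MeC(OEt)3 (6 eq), cat. EtCO2H, 140 °C, EtOH distilled off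
Reagents that add atoms: none
Why: Johnson–Claisen rearrangement; the [3,3] shift is suprafacial across the ring allyl unit, so the new C–C bond forms on the face the C–O bond leaves and the (R)-carbinol is transferred into the (S) ring carbon next to the gem-dimethyl group.

**Step 4**
Reactants: 9 ethyl [(1S)-2,6,6-trimethylcyclohex-2-en-1-yl]acetate
Product: 10 2-[(1S)-2,6,6-trimethylcyclohex-2-en-1-yl]ethan-1-ol
Conditions: LiAlH4, Et2O, 0 °C to rt; Fieser work-up
Reagents that add atoms: none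
Why: Hydride reduction of an ester to the primary alcohol; the ring stereocentre is not acidic and the isolated olefin is inert.

**Step 5**
Reactants: 10 2-[(1S)-2,6,6-trimethylcyclohex-2-en-1-yl]ethan-1-ol
Product: 11 (6S)-6-(2-bromoethyl)-1,5,5-trimethylcyclohex-1-ene
Conditions: CBr4, PPh3, CH2Cl2, 0 °C to rt
Reagents that add atoms: carbon tetrabromide, BrC(Br)(Br)Br
Why: Appel bromination is an SN2 displacement at a primary carbon under neutral conditions, so no cation forms and the ring olefin does not migrate.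

**Step 6**
Reactants: 11 (6S)-6-(2-bromoethyl)-1,5,5-trimethylcyclohex-1-ene
Product: 13 3-[(1S)-2,6,6-trimethylcyclohex-2-en-1-yl]propanoic acid, via Grignard reagent 12 (not isolated)
Conditions: Mg, cat. I2, THF, 40 °C; CO2 (g), −10 °C to rt; 1 M HCl
Reagents that add atoms: carbon dioxide, O=C=O
Why: Grignard formation from a primary bromide and carboxylation adds the one carbon (C7) needed before the chain-building sequence.

**Step 7**
Reactants: 13 3-[(1S)-2,6,6-trimethylcyclohex-2-en-1-yl]propanoic acid; 14 methyl acetate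
Product: 17 methyl 3-oxo-5-[(1S)-2,6,6-trimethylcyclohex-2-en-1-yl]pentanoate, via acyl imidazolide 15 (not isolated), via lithium enolate 16 (not isolated)
Conditions: 13, CDI, THF, rt; separately 14, LDA (3 eq), THF, −78 °C; combine at −78 to −40 °C; aq. HCl to pH 3
Reagents that add atoms: none
Why: Crossed Claisen condensation in which the ester enolate is C-acylated by the acyl imidazolide at low temperature, and the excess enolate deprotonates the β-keto ester product, making the step irreversible.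

**Step 8**
Reactants: 17 methyl 3-oxo-5-[(1S)-2,6,6-trimethylcyclohex-2-en-1-yl]pentanoate
Product: 19 methyl (2Z)-3-[(diethoxyphosphoryl)oxy]-5-[(1S)-2,6,6-trimethylcyclohex-2-en-1-yl]pent-2-enoate, via sodium enolate 18 (not isolated)
Conditions: NaH, Et2O, 0 °C; ClP(O)(OEt)2, 0 °C to rt
Reagents that add atoms: diethyl chlorophosphate, CCOP(=O)(Cl)OCC
Why: O-Phosphorylation of the chelated sodium enolate of a β-keto ester gives the (Z)-enol phosphate selectively (Weiler enol phosphate formation).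

**Step 9**
Reactants: 19 methyl (2Z)-3-[(diethoxyphosphoryl)oxy]-5-[(1S)-2,6,6-trimethylcyclohex-2-en-1-yl]pent-2-enoate
Product: 20 methyl (2E)-3-methyl-5-[(1S)-2,6,6-trimethylcyclohex-2-en-1-yl]pent-2-enoate
Conditions: Me2CuLi (2.5 eq, from MeLi and CuI), Et2O, −78 to −45 °C; aq. NH4Cl/NH3
Reagents that add atoms: lithium dimethylcuprate, [Li+].C[Cu-]C (made from methyllithium, [Li]C, and copper(I) iodide, [Cu]I)
Why: Cuprate addition–elimination on the enol phosphate replaces the phosphate by methyl with retention of geometry, so the (Z)-phosphate gives the (E)-trisubstituted enoate (Weiler olefin synthesis).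

**Step 10**
Reactants: 20 methyl (2E)-3-methyl-5-[(1S)-2,6,6-trimethylcyclohex-2-en-1-yl]pent-2-enoate
Product: 21 (2E)-3-methyl-5-[(1S)-2,6,6-trimethylcyclohex-2-en-1-yl]pent-2-en-1-ol
Conditions: DIBAL-H (2.5 eq), CH2Cl2, −78 to 0 °C; Rochelle salt
Reagents that add atoms: none
Why: DIBAL-H gives clean 1,2-reduction of the enoate to the allylic alcohol without touching the olefin geometry.

**Step 11**
Reactants: 21 (2E)-3-methyl-5-[(1S)-2,6,6-trimethylcyclohex-2-en-1-yl]pent-2-en-1-ol
Product: 22 (6S)-6-[(3E)-5-bromo-3-methylpent-3-en-1-yl]-1,5,5-trimethylcyclohex-1-ene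
Conditions: CBr4, PPh3, CH2Cl2, −20 to 0 °C; used crude
Reagents that add atoms: carbon tetrabromide, BrC(Br)(Br)Br
Why: Appel bromination of a primary allylic alcohol proceeds by SN2 under neutral conditions, as for geraniol, without allylic transposition or E/Z loss.

**Step 12**
Reactants: 22 (6S)-6-[(3E)-5-bromo-3-methylpent-3-en-1-yl]-1,5,5-trimethylcyclohex-1-ene; 23 methyl acetoacetate
Product: 25 methyl (6E)-7-methyl-3-oxo-9-[(1S)-2,6,6-trimethylcyclohex-2-en-1-yl]non-6-enoate, via acetoacetate dianion 24 (not isolated)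
Conditions: 23, NaH, THF, 0 °C; n-BuLi, 0 °C; then 22, 0 °C to rt; aq. NH4Cl
Reagents that add atoms: none
Why: Weiler alkylation, in which the more nucleophilic γ-carbon of the acetoacetate dianion displaces the primary allylic bromide by SN2.

**Step 13**
Reactants: 25 methyl (6E)-7-methyl-3-oxo-9-[(1S)-2,6,6-trimethylcyclohex-2-en-1-yl]non-6-enoate
Product: 27 methyl (2Z,6E)-3-[(diethoxyphosphoryl)oxy]-7-methyl-9-[(1S)-2,6,6-trimethylcyclohex-2-en-1-yl]nona-2,6-dienoate, via sodium enolate 26 (not isolated)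
Conditions: NaH, Et2O, 0 °C; ClP(O)(OEt)2, 0 °C to rt
Reagents that add atoms: diethyl chlorophosphate, CCOP(=O)(Cl)OCC
Why: Same (Z)-selective enol phosphate formation from the chelated sodium enolate as in step 8.

**Step 14**
Reactants: 27 methyl (2Z,6E)-3-[(diethoxyphosphoryl)oxy]-7-methyl-9-[(1S)-2,6,6-trimethylcyclohex-2-en-1-yl]nona-2,6-dienoate
Product: 28 methyl (2E,6E)-3,7-dimethyl-9-[(1S)-2,6,6-trimethylcyclohex-2-en-1-yl]nona-2,6-dienoate
Conditions: Me2CuLi (2.5 eq, from MeLi and CuI), Et2O, −78 to −45 °C; aq. NH4Cl/NH3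
Reagents that add atoms: lithium dimethylcuprate, [Li+].C[Cu-]C (made from methyllithium, [Li]C, and copper(I) iodide, [Cu]I)
Why: Stereoretentive cuprate substitution of the (Z)-enol phosphate sets the 2E olefin, and the isolated 6E olefin is inert.

**Step 15**
Reactants: 28 methyl (2E,6E)-3,7-dimethyl-9-[(1S)-2,6,6-trimethylcyclohex-2-en-1-yl]nona-2,6-dienoate
Product: 29 (2E,6E)-3,7-dimethyl-9-[(1S)-2,6,6-trimethylcyclohex-2-en-1-yl]nona-2,6-dien-1-ol
Conditions: DIBAL-H (2.5 eq), CH2Cl2, −78 to 0 °C; Rochelle salt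
Reagents that add atoms: none
Why: DIBAL-H 1,2-reduction of the enoate gives the primary allylic alcohol with all olefins unchanged.

**Step 16**
Reactants: 29 (2E,6E)-3,7-dimethyl-9-[(1S)-2,6,6-trimethylcyclohex-2-en-1-yl]nona-2,6-dien-1-ol; 30 α-linolenic acid ((9Z,12Z,15Z)-octadeca-9,12,15-trienoic acid)
Product: 32 (2E,6E)-3,7-dimethyl-9-[(1S)-2,6,6-trimethylcyclohex-2-en-1-yl]nona-2,6-dien-1-yl (9Z,12Z,15Z)-octadeca-9,12,15-trienoate, via O-acylisourea 31 (not isolated)
Conditions: DCC (1.2 eq), DMAP (0.1 eq), CH2Cl2, 0 °C to rt, Ar, dark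
Reagents that add atoms: none
Why: Steglich esterification is neutral and mild, so the skipped all-Z triene and the allylic alcohol are not isomerised and no stereocentre is touched.

**Compound list**
1 | isobutyraldehyde | CC(C)C=O | starting material
2 | ethyl vinyl ketone (pent-1-en-3-one) | CCC(=O)C=C | starting material
3 | 2,2-dimethyl-5-oxoheptanal | CCC(=O)CCC(C)(C)C=O | intermediate
4 | 2,4,4-trimethylcyclohex-2-en-1-one | CC1=CC(C)(C)CCC1=O | intermediate
5 | (1R)-2,4,4-trimethylcyclohex-2-en-1-ol | O[C@@H]1CCC(C)(C)C=C1C | intermediate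
6 | triethyl orthoacetate | CC(OCC)(OCC)OCC | starting material
7 | mixed orthoester, (1R)-1-(1,1-diethoxyethoxy)-2,4,4-trimethylcyclohex-2-ene | CC(OCC)(OCC)O[C@@H]1CCC(C)(C)C=C1C | intermediate
8 | ketene acetal, (1R)-1-[(1-ethoxyethenyl)oxy]-2,4,4-trimethylcyclohex-2-ene | C=C(OCC)O[C@@H]1CCC(C)(C)C=C1C | intermediate
9 | ethyl [(1S)-2,6,6-trimethylcyclohex-2-en-1-yl]acetate | CCOC(=O)C[C@@H]1C(C)=CCCC1(C)C | intermediate
10 | 2-[(1S)-2,6,6-trimethylcyclohex-2-en-1-yl]ethan-1-ol | OCC[C@@H]1C(C)=CCCC1(C)C | intermediate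
11 | (6S)-6-(2-bromoethyl)-1,5,5-trimethylcyclohex-1-ene | BrCC[C@@H]1C(C)=CCCC1(C)C | intermediate
12 | Grignard reagent, {2-[(1S)-2,6,6-trimethylcyclohex-2-en-1-yl]ethyl}magnesium bromide | Br[Mg]CC[C@@H]1C(C)=CCCC1(C)C | intermediate
13 | 3-[(1S)-2,6,6-trimethylcyclohex-2-en-1-yl]propanoic acid | OC(=O)CC[C@@H]1C(C)=CCCC1(C)C | intermediate
14 | methyl acetate | COC(C)=O | starting material
15 | acyl imidazolide, 1-{3-[(1S)-2,6,6-trimethylcyclohex-2-en-1-yl]propanoyl}imidazole | O=C(CC[C@@H]1C(C)=CCCC1(C)C)n1ccnc1 | intermediate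
16 | lithium enolate of methyl acetate | [Li+].C=C([O-])OC | intermediate
17 | methyl 3-oxo-5-[(1S)-2,6,6-trimethylcyclohex-2-en-1-yl]pentanoate | COC(=O)CC(=O)CC[C@@H]1C(C)=CCCC1(C)C | intermediate
18 | sodium (Z)-enolate of 17 | [Na+].[O-]/C(CC[C@@H]1C(C)=CCCC1(C)C)=C\C(=O)OC | intermediate
19 | methyl (2Z)-3-[(diethoxyphosphoryl)oxy]-5-[(1S)-2,6,6-trimethylcyclohex-2-en-1-yl]pent-2-enoate | CCOP(=O)(OCC)O/C(CC[C@@H]1C(C)=CCCC1(C)C)=C\C(=O)OC | intermediate
20 | methyl (2E)-3-methyl-5-[(1S)-2,6,6-trimethylcyclohex-2-en-1-yl]pent-2-enoate | COC(=O)/C=C(\C)CC[C@@H]1C(C)=CCCC1(C)C | intermediate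
21 | (2E)-3-methyl-5-[(1S)-2,6,6-trimethylcyclohex-2-en-1-yl]pent-2-en-1-ol | OC/C=C(\C)CC[C@@H]1C(C)=CCCC1(C)C | intermediate
22 | (6S)-6-[(3E)-5-bromo-3-methylpent-3-en-1-yl]-1,5,5-trimethylcyclohex-1-ene | BrC/C=C(\C)CC[C@@H]1C(C)=CCCC1(C)C | intermediate
23 | methyl acetoacetate | COC(=O)CC(C)=O | starting material
24 | acetoacetate dianion (sodium lithium salt of methyl acetoacetate) | [Na+].[Li+].C=C([O-])C=C([O-])OC | intermediate
25 | methyl (6E)-7-methyl-3-oxo-9-[(1S)-2,6,6-trimethylcyclohex-2-en-1-yl]non-6-enoate | COC(=O)CC(=O)CC/C=C(\C)CC[C@@H]1C(C)=CCCC1(C)C | intermediate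
26 | sodium (Z)-enolate of 25 | [Na+].[O-]/C(CC/C=C(\C)CC[C@@H]1C(C)=CCCC1(C)C)=C\C(=O)OC | intermediate
27 | methyl (2Z,6E)-3-[(diethoxyphosphoryl)oxy]-7-methyl-9-[(1S)-2,6,6-trimethylcyclohex-2-en-1-yl]nona-2,6-dienoate | CCOP(=O)(OCC)O/C(CC/C=C(\C)CC[C@@H]1C(C)=CCCC1(C)C)=C\C(=O)OC | intermediate
28 | methyl (2E,6E)-3,7-dimethyl-9-[(1S)-2,6,6-trimethylcyclohex-2-en-1-yl]nona-2,6-dienoate | COC(=O)/C=C(\C)CC/C=C(\C)CC[C@@H]1C(C)=CCCC1(C)C | intermediate
29 | (2E,6E)-3,7-dimethyl-9-[(1S)-2,6,6-trimethylcyclohex-2-en-1-yl]nona-2,6-dien-1-ol | OC/C=C(\C)CC/C=C(\C)CC[C@@H]1C(C)=CCCC1(C)C | intermediate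
30 | α-linolenic acid, (9Z,12Z,15Z)-octadeca-9,12,15-trienoic acid | CC/C=C\C/C=C\C/C=C\CCCCCCCC(=O)O | starting material
31 | O-acylisourea of 30 with DCC | CC/C=C\C/C=C\C/C=C\CCCCCCCC(=O)OC(NC1CCCCC1)=NC1CCCCC1 | intermediate
32 | (2E,6E)-3,7-dimethyl-9-[(1S)-2,6,6-trimethylcyclohex-2-en-1-yl]nona-2,6-dien-1-yl (9Z,12Z,15Z)-octadeca-9,12,15-trienoate | CC/C=C\C/C=C\C/C=C\CCCCCCCC(=O)OC/C=C(\C)CC/C=C(\C)CC[C@@H]1C(C)=CCCC1(C)C | target

**Totals**
Total step count: 16. Longest linear sequence: 16 steps (1 + 2 to 32); compounds 6, 14, 23 and 30 are bought and enter directly.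

**Steps most likely to fail, with fallbacks**

Step 3 (Johnson–Claisen). The new bond forms at a ring carbon next to the gem-dimethyl group, and the acid at 140 °C may dehydrate 5 to dienes. The fallback sets out from 5 and comes back at 10. Acetylation (Ac2O, pyridine, DMAP) gives (1R)-2,4,4-trimethylcyclohex-2-en-1-yl acetate F4. LDA with TMSCl in THF at −78 °C converts it into the silyl ketene acetal F5. Warming to 60 °C brings about the Ireland–Claisen rearrangement to trimethylsilyl [(1S)-2,6,6-trimethylcyclohex-2-en-1-yl]acetate F6, which aqueous work-up hydrolyses to [(1S)-2,6,6-trimethylcyclohex-2-en-1-yl]acetic acid F7. LiAlH4 in Et2O reduces this acid to 10.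

Step 2 (CBS reduction). The ee may fall short of what a single-enantiomer target needs. The fallback sets out from 4 and comes back at 5. Luche reduction (NaBH4, CeCl3·7H2O, MeOH, 0 °C) gives racemic 2,4,4-trimethylcyclohex-2-en-1-ol F1. Kinetic resolution with immobilised Candida antarctica lipase B and vinyl butanoate in hexane at 30 °C (about 50% conversion, Kazlauskas-rule (R)-selectivity) gives (1R)-2,4,4-trimethylcyclohex-2-en-1-yl butanoate F2 and leaves (1S)-2,4,4-trimethylcyclohex-2-en-1-ol F3, which is separated and can be re-oxidised to 4. K2CO3 in MeOH cleaves the butanoate to 5.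

Step 9 (enol phosphate/cuprate coupling). Warming too far can erode the E geometry or give double addition. The fallback sets out from 11 and comes back at 20, bypassing steps 6–9. Lithium acetylide–ethylenediamine complex in DMSO at rt displaces the bromide to give (6S)-6-(but-3-yn-1-yl)-1,5,5-trimethylcyclohex-1-ene F8. Negishi carboalumination (Me3Al, cat. Cp2ZrCl2, CH2Cl2, rt) adds Me and Al syn to give the (E)-alkenyl dimethylalane F9. Trapping with methyl chloroformate gives 20 with the E geometry fixed by the syn addition.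

**Further compounds**
F1 | step 2 | racemic 2,4,4-trimethylcyclohex-2-en-1-ol | CC1=CC(C)(C)CCC1O
F2 | step 2 | (1R)-2,4,4-trimethylcyclohex-2-en-1-yl butanoate | CCCC(=O)O[C@@H]1CCC(C)(C)C=C1C
F3 | step 2 | (1S)-2,4,4-trimethylcyclohex-2-en-1-ol | O[C@H]1CCC(C)(C)C=C1C
F4 | step 3 | (1R)-2,4,4-trimethylcyclohex-2-en-1-yl acetate | CC(=O)O[C@@H]1CCC(C)(C)C=C1C
F5 | step 3 | silyl ketene acetal, trimethyl({1-[(1R)-2,4,4-trimethylcyclohex-2-en-1-yl]oxyethenyl}oxy)silane | C=C(O[Si](C)(C)C)O[C@@H]1CCC(C)(C)C=C1C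
F6 | step 3 | trimethylsilyl [(1S)-2,6,6-trimethylcyclohex-2-en-1-yl]acetate | C[Si](C)(C)OC(=O)C[C@@H]1C(C)=CCCC1(C)C
F7 | step 3 | [(1S)-2,6,6-trimethylcyclohex-2-en-1-yl]acetic acid | OC(=O)C[C@@H]1C(C)=CCCC1(C)C
F8 | step 9 | (6S)-6-(but-3-yn-1-yl)-1,5,5-trimethylcyclohex-1-ene | C#CCC[C@@H]1C(C)=CCCC1(C)C
F9 | step 9 | dimethyl{(1E)-2-methyl-4-[(1S)-2,6,6-trimethylcyclohex-2-en-1-yl]but-1-en-1-yl}alane | C[Al](C)/C=C(\C)CC[C@@H]1C(C)=CCCC1(C)C
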